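**Retrosynthetic overview**
- The isopropylidene terminus comes last, by cross-metathesis of a terminal vinyl group on the finished macrocycle (it is carried as an allyl group so that ozone can single out the ring alkene of limonene earlier).
- The only ring (14-membered) is closed by intramolecular Z-selective Still–Gennari olefination, forming C3=C4 of a seco aldehyde–phosphonate.
- The seco chain is joined at C12–C13 by a nickel-electrocatalytic coupling: the C13 radical, released from the ozonolysis-derived α-methoxy hydroperoxide of allyl-limonene, is coupled to a (Z)-alkenyl iodide, which fixes the 11Z alkene.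
- The alkenyl iodide–phosphonate comes from 4-pentyn-1-ol: Stork–Zhao iodo-olefination (11Z), Negishi carboalumination/ethylene oxide (7E), Appel iodination, phosphonoacetate alkylation.
- The single stereocentre (C1) is bought in (R)-(+)-limonene, which is allylated at its isopropenyl methyl group; no bond to C1 is made or broken.

Convention and assumption: skeleton positions are counted from the stereocentre as C1 towards the ester-bearing alkene (C3=C4; then C7=C8 E, C11=C12 Z), compound names use their own locants, and 1, 6, 8 and all reagents are taken as commercial.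

**Step 1**
Reactants: 1 4-pentyn-1-ol
Product: 3 (Z)-6-iodohept-5-en-1-yne, via 4-pentynal 2 (not isolated)
Conditions: Dess–Martin periodinane, CH2Cl2, 0 → 20 °C, filtered solution used directly; EtPPh3I, n-BuLi, THF, then I2, −78 °C, then NaN(SiMe3)2, then the aldehyde solution, −78 → −20 °C
Reagents that add atoms: ethyltriphenylphosphonium iodide CC[P+](c1ccccc1)(c1ccccc1)c1ccccc1.[I-]; iodine II
Why: Dess–Martin oxidation gives the volatile aldehyde, and the Stork–Zhao variant of the Wittig reaction with the α-iodo ylide is kinetically Z-selective (iodine cis to the chain), which fixes the future 11Z geometry.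

**Step 2**
Reactants: 3 (Z)-6-iodohept-5-en-1-yne
Product: 4 (3E,7Z)-8-iodo-4-methylnona-3,7-dien-1-ol
Conditions: AlMe3 (2.5 equiv), Cp2ZrCl2 (0.2 equiv), CH2Cl2, 0 → 20 °C; volatiles removed; MeLi (1.0 equiv), THF/hexane, −78 °C; ethylene oxide, −78 → 0 °C; 1 M HCl
Reagents that add atoms: trimethylaluminium C[Al](C)C; ethylene oxide C1CO1
Why: Negishi zirconium-catalysed carboalumination adds methyl and aluminium syn and regioselectively across the terminal alkyne only, and the derived alanate opens ethylene oxide with retention, giving the E-homoallylic alcohol (future 7E).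

**Step 3**
Reactants: 4 (3E,7Z)-8-iodo-4-methylnona-3,7-dien-1-ol
Product: 5 (2Z,6E)-2,9-diiodo-6-methylnona-2,6-diene
Conditions: I2, PPh3, imidazole, CH2Cl2, 0 → 20 °C
Reagents that add atoms: iodine II
Why: Appel iodination of the primary alcohol is neutral and leaves both alkenes and the alkenyl iodide untouched.

**Step 4**
Reactants: 5 (2Z,6E)-2,9-diiodo-6-methylnona-2,6-diene; 6 methyl 2-[bis(2,2,2-trifluoroethoxy)phosphoryl]acetate
Product: 7 methyl (5E,9Z)-2-[bis(2,2,2-trifluoroethoxy)phosphoryl]-10-iodo-6-methylundeca-5,9-dienoate (racemic at C2)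
Conditions: 6 (1.5 equiv), NaH, DMF, 0 °C; then 5, 20 → 45 °C
Reagents that add atoms: none
Why: SN2 C-alkylation of the sodium salt of the Still–Gennari phosphonoacetate by the primary iodide; the alkenyl iodide cannot react, and the new phosphonate-bearing centre is destroyed in step 7.

**Step 5**
Reactants: 8 (R)-(+)-limonene
Product: 9 (4R)-4-(hexa-1,5-dien-2-yl)-1-methylcyclohex-1-ene
Conditions: n-BuLi, TMEDA, 20 °C, 18 h; then allyl bromide, THF, −78 → 20 °C
Reagents that add atoms: allyl bromide C=CCBr
Why: Allylic metalation of limonene occurs selectively at the isopropenyl methyl group to a symmetrical 2-substituted allyl anion, whose alkylation gives one product from either terminus and leaves the C4 stereocentre unchanged (known metalation–alkylation of limonene).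

**Step 6**
Reactants: 9 (4R)-4-(hexa-1,5-dien-2-yl)-1-methylcyclohex-1-ene; 7 methyl (5E,9Z)-2-[bis(2,2,2-trifluoroethoxy)phosphoryl]-10-iodo-6-methylundeca-5,9-dienoate
Product: 13 methyl (5E,9Z,13R)-2-[bis(2,2,2-trifluoroethoxy)phosphoryl]-13-(hexa-1,5-dien-2-yl)-6,10-dimethyl-15-oxopentadeca-5,9-dienoate, via hydroperoxy aldehyde 10 (not isolated), via hydroperoxy acetal 11 (not isolated), via coupled acetal 12 (not isolated)
Conditions: 9 (1.5 equiv), O3, CH2Cl2/MeOH 5:1, Sudan Red 7B end-point, −78 °C; TsOH·H2O (cat.), −78 → 20 °C; solid NaHCO3, solvent switch to DMF at 0 °C; then 7, NiCl2·6H2O (15 mol%), 4,4′-di-tert-butyl-2,2′-bipyridine (18 mol%), n-Bu4NBF4, DMF, Mg anode, carbon-felt cathode, 4 mA, 2.4 F/mol, 0 °C; then 1 M HCl, THF, 20 °C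
Reagents that add atoms: ozone [O-][O+]=O
Why: Proposed new method: Criegee ozonolysis of the most electron-rich (ring, trisubstituted) alkene in methanol puts the carbonyl oxide on the methyl-bearing carbon, where it is trapped as the α-methoxy hydroperoxide, and the aldehyde is masked as its dimethyl acetal; cathodically generated monovalent nickel then reduces the O–O bond by single-electron transfer, the α-methoxy alkoxy radical loses methyl acetate by β-scission, and the primary C13 radical is captured by the alkenylnickel species formed from 7 and zerovalent nickel, so that reductive elimination forges C12–C13 with retention of the Z alkene while C1 is never touched, after which dilute acid unmasks the aldehyde; the closest known reactions are the divalent-iron-mediated fragmentation of ozonolysis-derived α-methoxy hydroperoxides to alkyl radicals (dealkenylative functionalisation) and the nickel-electrocatalytic decarboxylative alkenylation of redox-active esters with alkenyl iodides, the new element being the hydroperoxide as the redox-active radical precursor in the nickel cycle.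

**Step 7**
Reactants: 13 methyl (5E,9Z,13R)-2-[bis(2,2,2-trifluoroethoxy)phosphoryl]-13-(hexa-1,5-dien-2-yl)-6,10-dimethyl-15-oxopentadeca-5,9-dienoate
Product: 14 methyl (1Z,4R,7Z,11E)-4-(hexa-1,5-dien-2-yl)-7,11-dimethylcyclotetradeca-1,7,11-triene-1-carboxylate
Conditions: K2CO3, 18-crown-6, toluene, 1 mM (slow addition of 13), 0 → 20 °C
Reagents that add atoms: none
Why: Intramolecular Still–Gennari (Horner–Wadsworth–Emmons) olefination: the electron-poor bis(trifluoroethyl) phosphonate eliminates faster than its adduct equilibrates, so the ester ends cis to C2 (1Z by name), and high dilution with a mild base favours the 14-membered ring over oligomers; the remote stereocentre is not affected.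

**Step 8**
Reactants: 14 methyl (1Z,4R,7Z,11E)-4-(hexa-1,5-dien-2-yl)-7,11-dimethylcyclotetradeca-1,7,11-triene-1-carboxylate
Product: 15 methyl (1Z,4R,7Z,11E)-7,11-dimethyl-4-(6-methylhepta-1,5-dien-2-yl)cyclotetradeca-1,7,11-triene-1-carboxylate (CNP0163659.2)
Conditions: second-generation Grubbs catalyst (5 mol%), 2-methyl-2-butene/CH2Cl2, 35 °C
Reagents that add atoms: 2-methyl-2-butene CC=C(C)C
Why: Olefin cross-metathesis with excess 2-methyl-2-butene converts only the monosubstituted terminal alkene into the isopropylidene group; the 1,1-disubstituted, trisubstituted and enoate alkenes are too hindered or electron-poor to react.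

**Compound list**
1 | 4-pentyn-1-ol | C#CCCCO | starting material
2 | 4-pentynal | C#CCCC=O | intermediate
3 | (Z)-6-iodohept-5-en-1-yne | C#CCC/C=C(/C)I | intermediate
4 | (3E,7Z)-8-iodo-4-methylnona-3,7-dien-1-ol | OCC/C=C(\C)CC/C=C(/C)I | intermediate
5 | (2Z,6E)-2,9-diiodo-6-methylnona-2,6-diene | ICC/C=C(\C)CC/C=C(/C)I | intermediate
6 | methyl 2-[bis(2,2,2-trifluoroethoxy)phosphoryl]acetate | COC(=O)CP(=O)(OCC(F)(F)F)OCC(F)(F)F | starting material
7 | methyl (5E,9Z)-2-[bis(2,2,2-trifluoroethoxy)phosphoryl]-10-iodo-6-methylundeca-5,9-dienoate (racemic at C2) | COC(=O)C(CC/C=C(\C)CC/C=C(/C)I)P(=O)(OCC(F)(F)F)OCC(F)(F)F | intermediate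
8 | (R)-(+)-limonene | CC1=CC[C@@H](CC1)C(C)=C | starting material
9 | (4R)-4-(hexa-1,5-dien-2-yl)-1-methylcyclohex-1-ene | CC1=CC[C@@H](CC1)C(=C)CCC=C | intermediate
10 | (3R)-3-(hexa-1,5-dien-2-yl)-6-hydroperoxy-6-methoxyheptanal (both C6 epimers) | O=CC[C@@H](CCC(C)(OC)OO)C(=C)CCC=C | intermediate
11 | (3R)-3-(hexa-1,5-dien-2-yl)-6-hydroperoxy-1,1,6-trimethoxyheptane (both C6 epimers) | COC(OC)C[C@@H](CCC(C)(OC)OO)C(=C)CCC=C | intermediate
12 | methyl (5E,9Z,13R)-2-[bis(2,2,2-trifluoroethoxy)phosphoryl]-13-(hexa-1,5-dien-2-yl)-15,15-dimethoxy-6,10-dimethylpentadeca-5,9-dienoate (both C2 epimers) | COC(=O)C(CC/C=C(\C)CC/C=C(/C)CC[C@H](CC(OC)OC)C(=C)CCC=C)P(=O)(OCC(F)(F)F)OCC(F)(F)F | intermediate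
13 | methyl (5E,9Z,13R)-2-[bis(2,2,2-trifluoroethoxy)phosphoryl]-13-(hexa-1,5-dien-2-yl)-6,10-dimethyl-15-oxopentadeca-5,9-dienoate (both C2 epimers) | COC(=O)C(CC/C=C(\C)CC/C=C(/C)CC[C@H](CC=O)C(=C)CCC=C)P(=O)(OCC(F)(F)F)OCC(F)(F)F | intermediate
14 | methyl (1Z,4R,7Z,11E)-4-(hexa-1,5-dien-2-yl)-7,11-dimethylcyclotetradeca-1,7,11-triene-1-carboxylate | C=CCCC(=C)[C@H]1C/C=C(\C(=O)OC)CC/C=C(\C)CC/C=C(/C)CC1 | intermediate
15 | methyl (1Z,4R,7Z,11E)-7,11-dimethyl-4-(6-methylhepta-1,5-dien-2-yl)cyclotetradeca-1,7,11-triene-1-carboxylate | C=C(CCC=C(C)C)[C@H]1C/C=C(\C(=O)OC)CC/C=C(\C)CC/C=C(/C)CC1 | target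

**Step count**
Total: 8 steps. Longest linear sequence: 7 steps (steps 1, 2, 3, 4, 6, 7, 8 from 4-pentyn-1-ol); the limonene branch joins after one step (step 5).

**Steps most likely to fail, with fallbacks**

Step 6 (the proposed new coupling) is the main risk. Ozone may also attack the 1,1-disubstituted alkene, and the Criegee fragmentation is not fully regioselective. The cathode may reduce the peroxide by two electrons to the ketone. The alkoxy or C13 radical may undergo 1,5-hydrogen transfer (from C1–H or the side-chain allylic CH2). The hydroxide released may damage the trifluoroethyl phosphonate. The fallback uses only known chemistry, sets out from 9 and comes back at 12. Ozonolysis of 9 with the same acetalisation but reductive work-up (Me2S) gives (5R)-5-(hexa-1,5-dien-2-yl)-7,7-dimethoxyheptan-2-one F1. Haloform cleavage (NaOBr, dioxane/water, 0 °C, buffered work-up) gives (4R)-4-(hexa-1,5-dien-2-yl)-6,6-dimethoxyhexanoic acid F2. N-Hydroxyphthalimide and diisopropylcarbodiimide give the redox-active ester 1,3-dioxoisoindolin-2-yl (4R)-4-(hexa-1,5-dien-2-yl)-6,6-dimethoxyhexanoate F3. Nickel-electrocatalytic decarboxylative alkenylation of F3 with 7 (NiCl2·6H2O, 2,2′-bipyridine, AgNO3, DMF, Mg anode) gives 12, which is hydrolysed to 13 as in step 6. This adds three steps.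

Step 7 (macrocyclic olefination) may give oligomers or an eroded Z:E ratio, since Z selectivity of Still–Gennari reagents is less dependable in ring closures. The fallback fixes the enoate geometry before the ring is closed and closes the ring at C4–C5 instead; it sets out from 4 and comes back at 14. Alcohol 4 (in place of 7) is coupled with hydroperoxide 11 as in step 6, or with F3 as above, to give (3E,7Z,11R)-11-(hexa-1,5-dien-2-yl)-13,13-dimethoxy-4,8-dimethyltrideca-3,7-dien-1-ol F4. Acid work-up gives (3R,6Z,10E)-3-(hexa-1,5-dien-2-yl)-13-hydroxy-6,10-dimethyltrideca-6,10-dienal F5. Horner–Wadsworth–Emmons reaction with methyl bis(2,2,2-trifluoroethyl) bromophosphonoacetate (KOt-Bu, 18-crown-6, THF, −78 °C), a reagent known to give (E)-α-bromoacrylates, gives methyl (2E,5R,8Z,12E)-2-bromo-5-(hexa-1,5-dien-2-yl)-15-hydroxy-8,12-dimethylpentadeca-2,8,12-trienoate F6. Appel iodination gives methyl (2E,5R,8Z,12E)-2-bromo-5-(hexa-1,5-dien-2-yl)-15-iodo-8,12-dimethylpentadeca-2,8,12-trienoate F7. Zinc insertion (Zn, LiCl, THF) gives [(3E,7Z,11R,13E)-14-bromo-11-(hexa-1,5-dien-2-yl)-15-methoxy-4,8-dimethyl-15-oxopentadeca-3,7,13-trien-1-yl]zinc iodide F8. Intramolecular Negishi coupling (Pd(PPh3)4, THF, high dilution) then closes the ring with retention of the alkene geometry to 14.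

Step 2 (alanate opening of ethylene oxide beside an alkenyl iodide) may fail through attack of the alkyllithium on the C–I bond or through imperfect carboalumination regiochemistry. The fallback does the organoaluminium chemistry before the iodo-olefination; it sets out from 1 and comes back at 5. Silylation of 1 (TBSCl, imidazole) gives tert-butyldimethyl(pent-4-yn-1-yloxy)silane F9. Carboalumination, n-BuLi and ethylene oxide give (E)-7-[(tert-butyldimethylsilyl)oxy]-4-methylhept-3-en-1-ol F10. Appel iodination gives tert-butyl{[(E)-7-iodo-4-methylhept-4-en-1-yl]oxy}dimethylsilane F11. Desilylation (n-Bu4NF) gives (E)-7-iodo-4-methylhept-4-en-1-ol F12. Dess–Martin oxidation gives (E)-7-iodo-4-methylhept-4-enal F13, and Stork–Zhao olefination as in step 1 gives 5 directly. This adds two steps.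

**Further compounds**
F1 | step 6 | (5R)-5-(hexa-1,5-dien-2-yl)-7,7-dimethoxyheptan-2-one | CC(=O)CC[C@H](CC(OC)OC)C(=C)CCC=C
F2 | step 6 | (4R)-4-(hexa-1,5-dien-2-yl)-6,6-dimethoxyhexanoic acid | OC(=O)CC[C@H](CC(OC)OC)C(=C)CCC=C
F3 | step 6 | 1,3-dioxoisoindolin-2-yl (4R)-4-(hexa-1,5-dien-2-yl)-6,6-dimethoxyhexanoate | O=C(CC[C@H](CC(OC)OC)C(=C)CCC=C)ON1C(=O)c2ccccc2C1=O
F4 | step 7 | (3E,7Z,11R)-11-(hexa-1,5-dien-2-yl)-13,13-dimethoxy-4,8-dimethyltrideca-3,7-dien-1-ol | OCC/C=C(\C)CC/C=C(/C)CC[C@H](CC(OC)OC)C(=C)CCC=C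
F5 | step 7 | (3R,6Z,10E)-3-(hexa-1,5-dien-2-yl)-13-hydroxy-6,10-dimethyltrideca-6,10-dienal | OCC/C=C(\C)CC/C=C(/C)CC[C@H](CC=O)C(=C)CCC=C
F6 | step 7 | methyl (2E,5R,8Z,12E)-2-bromo-5-(hexa-1,5-dien-2-yl)-15-hydroxy-8,12-dimethylpentadeca-2,8,12-trienoate | OCC/C=C(\C)CC/C=C(/C)CC[C@H](C/C=C(/Br)C(=O)OC)C(=C)CCC=C
F7 | step 7 | methyl (2E,5R,8Z,12E)-2-bromo-5-(hexa-1,5-dien-2-yl)-15-iodo-8,12-dimethylpentadeca-2,8,12-trienoate | ICC/C=C(\C)CC/C=C(/C)CC[C@H](C/C=C(/Br)C(=O)OC)C(=C)CCC=C
F8 | step 7 | [(3E,7Z,11R,13E)-14-bromo-11-(hexa-1,5-dien-2-yl)-15-methoxy-4,8-dimethyl-15-oxopentadeca-3,7,13-trien-1-yl]zinc iodide | I[Zn]CC/C=C(\C)CC/C=C(/C)CC[C@H](C/C=C(/Br)C(=O)OC)C(=C)CCC=C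
F9 | step 2 | tert-butyldimethyl(pent-4-yn-1-yloxy)silane | C#CCCCO[Si](C)(C)C(C)(C)C
F10 | step 2 | (E)-7-[(tert-butyldimethylsilyl)oxy]-4-methylhept-3-en-1-ol | OCC/C=C(\C)CCCO[Si](C)(C)C(C)(C)C
F11 | step 2 | tert-butyl{[(E)-7-iodo-4-methylhept-4-en-1-yl]oxy}dimethylsilane | ICC/C=C(\C)CCCO[Si](C)(C)C(C)(C)C
F12 | step 2 | (E)-7-iodo-4-methylhept-4-en-1-ol | ICC/C=C(\C)CCCO
F13 | step 2 | (E)-7-iodo-4-methylhept-4-enal | ICC/C=C(\C)CCC=O
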